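Early on Z, the substrate, falls fast: at 0.833 h Wednesday's run already reads 86.3% of the charge, with E at 7.0%. E is the species Z forms with L, the dissolved reagent supplied by the held gas J. D is the product, and G is a further species that goes unread. After that early fall the decline is slower, and one number can carry it.

in all of them: J 47 mM (held)

| run | Z | remark | time |
|---|---|---|---|
| Saturday's | 0.28 M | run made earlier |  |
| Wednesday's | 1.1 M | run made earlier |  |
| flask | 0.56 M |  | 6.0 h |

| run | time / h | D / % | Z / % | E / % |
|---|---|---|---|---|
| Saturday's | 2.00 | 4.2 | 77.4 | 5.9 |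
| Saturday's | 4.00 | 6.9 | 65.0 | 5.4 |
| Saturday's | 5.00 | 8.2 | 61.0 | 5.1 |
| Saturday's | 8.00 | 14.0 | 47.0 | 3.7 |
| Wednesday's | 0.833 | 1.6 | 86.3 | 7.0 |
| Wednesday's | 2.50 | 4.2 | 74.7 | 6.6 |
| Wednesday's | 5.00 | 8.8 | 60.1 | 5.6 |
| Wednesday's | 8.00 | 12.6 | 45.8 | 4.2 |

(standard deviation of a reading: 0.5 percentage points)

- where most of what was charged as Z, at 6.0 h is found (D / E / Z)
- the largest share itself, whichever of these holds it, in percent of the Z charged

- at the start none of L is dissolved
- reactions considered so far: Z + L <-> E; Z <-> G; E -> D; J <-> L
- a reading or a percentage of Z is of its free form alone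

Take as zero of the scale a flask whose percentages ignore the charge. Against that zero, at 5.00 h the two runs differ by 0.9 percentage points, though Wednesday's charge is 3.93 times Saturday's. Between 5.00 h and 8.00 h, ln Z falls by 0.0869 h⁻¹ in Saturday's run and 0.0906 h⁻¹ in Wednesday's. Their mean 0.0887 h⁻¹ is λ, the late loss constant, a pseudo-first-order constant read from the readings.

Now two extremes, both reckoned by me. If your flask were Saturday's run, λ would carry Z from 5.00 h to 55.8% at 6.0 h. If it were Wednesday's, to 55.0%. Its charge of 0.56 M lies between theirs, so I place Z between those two values. D, at 14.0% even at 8.00 h in Saturday's run, stays far below.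

The forecast names Z at 55.5%, within 53.5% to 57.5%, on the ground that "the two runs match within noise".

The flask gives Z at 55.0%, with D at 10.5% and E at 4.61%, inside the forecast's range.

    Z + L ⇌ E, settled at all times (K = 1.80 L mol⁻¹)
    Z ⇌ G (K = 5.70, k = 0.00120 min⁻¹)
    E → D (k = 0.00500 min⁻¹)
    J ⇌ L, rate k4*(csat - [L]) (kL = 0.240 min⁻¹)

Of the two settings tried, time and charge, with the gas not among them, the time of reading can take Z out of the forecast's range: at 4.97 h or 7.15 h Z stands 5 points away, whereas charges from 0.070 M to 4.5 M keep it within those points. Run λ backwards from the 55.0% at 6.0 h to the same flask read at 2.5 h and you get 75.0%; that flask, read at 2.5 h, held 74.1% of its Z.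

(The earlier runs and the new flask are calculated for substances that don't exist.)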